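**Retrosynthetic overview**

- The target is reached from its hexamethyl ether by global O-demethylation; all six phenols stay as methyl ethers until the last step.
- The strategy rests on the dihydrofuran ring (O1, C2, C3, C3a, C7a). C3 is a benzylic carbon on ring A, ortho to the oxygen-bearing C7a, so O1–C7a–C3a–C3 can be unmasked as an ortho-quinone methide. C2 with its 2,4-dioxygenated aryl is then a one-carbon benzylidene unit, and C2–C3 and O1–C2 are cut together ([4+1]).
- The four-atom partner is a 2-[aryl(tosyl)methyl]phenol built on ring A. It comes from 4-bromo-2,6-dimethoxybenzaldehyde by Heck coupling (stilbene), chelation-controlled mono-demethylation, aryl Grignard addition and sulfinic acid substitution.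
- The one-carbon partner is the 2,4-dimethoxybenzyl sulfonium salt of C2-symmetric (2S,5S)-2,5-dimethylthiolane. The sulfide comes from (2R,5R)-hexane-2,5-diol by double inversion.
- Ring order: the four benzene rings are bought. The dihydrofuran ring is the only ring made, in step 8, where both stereocentres are set.

Key step: step 8

Assumption: the sense of induction is taken from the behaviour of 2,5-dimethylthiolanium benzylides toward aldehydes (bond formation on the ylide face away from the methyl group cis to the ylide carbon, then inversion on closure). Translated to the CIP ranking at C2 of a dihydrobenzofuran, the (2S,5S)-sulfide should give 2S; the (2R,5R)-sulfide from (2S,5S)-hexane-2,5-diol would be substituted if the sense proved opposite.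

**Route**

Step 1
Reactants: 1 4-bromo-2,6-dimethoxybenzaldehyde; 2 4-methoxystyrene
Product: 3 2,6-dimethoxy-4-[(E)-2-(4-methoxyphenyl)ethenyl]benzaldehyde
Conditions: Pd(OAc)2 (2 mol %), P(o-tol)3 (6 mol %), Et3N, DMF, 100 °C
Reagents that add atoms: none
Why: Mizoroki–Heck reaction, in which the C–Br bond para to the formyl group adds readily to zerovalent palladium and syn insertion at the terminal styrene carbon followed by syn β-hydride elimination should give the E-stilbene, the aldehyde and methyl ethers being inert.

Step 2
Reactants: 3 2,6-dimethoxy-4-[(E)-2-(4-methoxyphenyl)ethenyl]benzaldehyde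
Product: 4 2-hydroxy-6-methoxy-4-[(E)-2-(4-methoxyphenyl)ethenyl]benzaldehyde
Conditions: BCl3 (1.2 equiv), CH2Cl2, −78 → 0 °C; then H2O
Reagents that add atoms: none
Why: Chelation-controlled Lewis acid ether cleavage, in which BCl3 bridges the formyl oxygen and one flanking methoxy group so that chloride removes only that methyl, the resulting aryloxyboron chelate blocks a second cleavage, and the non-chelated 4'-methoxy group and the stilbene stay untouched at low temperature.

Step 3
Reactants: 4 2-hydroxy-6-methoxy-4-[(E)-2-(4-methoxyphenyl)ethenyl]benzaldehyde; 5 3,5-dimethoxyphenylmagnesium bromide (2.5 equiv, THF solution)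
Product: 6 2-[(3,5-dimethoxyphenyl)(hydroxy)methyl]-3-methoxy-5-[(E)-2-(4-methoxyphenyl)ethenyl]phenol (racemic)
Conditions: THF, 0 °C → rt; cold aq NH4Cl; crude product taken on
Reagents that add atoms: none
Why: Grignard 1,2-addition to a salicylaldehyde, in which the first equivalent forms the magnesium phenoxide and the second adds to the formyl group; the new carbinol centre is racemic and is erased later when it becomes sp2 in the quinone methide.

Step 4
Reactants: 6 2-[(3,5-dimethoxyphenyl)(hydroxy)methyl]-3-methoxy-5-[(E)-2-(4-methoxyphenyl)ethenyl]phenol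
Product: 7 2-[(3,5-dimethoxyphenyl)(4-methylbenzenesulfonyl)methyl]-3-methoxy-5-[(E)-2-(4-methoxyphenyl)ethenyl]phenol (racemic)
Conditions: TolSO2H (1.5 equiv), CH2Cl2, rt
Reagents that add atoms: 4-methylbenzenesulfinic acid, Cc1ccc(S(=O)O)cc1
Why: Acid-promoted SN1 substitution, in which the doubly benzylic carbinol, activated by the ortho-hydroxy and ortho-methoxy groups, ionises under the acidity of the sulfinic acid itself and S-attack of the sulfinate gives the crystalline sulfone as the thermodynamic product.

Step 5
Reactants: 8 (2R,5R)-hexane-2,5-diol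
Product: 9 (2R,5R)-hexane-2,5-diyl dimethanesulfonate
Conditions: MsCl (2.4 equiv), Et3N, CH2Cl2, 0 °C
Reagents that add atoms: methanesulfonyl chloride, CS(=O)(=O)Cl
Why: O-Sulfonylation of both secondary alcohols, which breaks no C–O bond and therefore keeps both stereocentres.

Step 6
Reactants: 9 (2R,5R)-hexane-2,5-diyl dimethanesulfonate
Product: 11 (2S,5S)-2,5-dimethylthiolane, via monothiolate 10 (not isolated)
Conditions: Na2S·9H2O, DMSO, 20 → 40 °C; pentane extraction, distillation
Reagents that add atoms: sodium sulfide, [Na+].[Na+].[S-2]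
Why: Double SN2 thioether synthesis, in which sulfide displaces the first mesylate with inversion and the resulting thiolate closes the ring 5-exo-tet with a second inversion, so that the (2R,5R)-diester should give the (2S,5S)-thiolane.

Step 7
Reactants: 11 (2S,5S)-2,5-dimethylthiolane; 12 2,4-dimethoxybenzyl alcohol
Product: 13 (2S,5S)-1-[(2,4-dimethoxyphenyl)methyl]-2,5-dimethylthiolan-1-ium tetrafluoroborate
Conditions: HBF4·OEt2 (1.0 equiv), CH2Cl2, 4 Å MS, −20 → 0 °C; precipitation with Et2O, stored cold
Reagents that add atoms: tetrafluoroboric acid (diethyl ether complex), [H+].F[B-](F)(F)F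
Why: Dehydrative S-alkylation (SN1), in which the acid ionises the electron-rich benzyl alcohol, the sulfide traps the cation and the non-nucleophilic tetrafluoroborate cannot reverse it; sulfur is not a stereocentre because the sulfide is C2-symmetric.

Step 8
Reactants: 7 2-[(3,5-dimethoxyphenyl)(4-methylbenzenesulfonyl)methyl]-3-methoxy-5-[(E)-2-(4-methoxyphenyl)ethenyl]phenol; 13 (2S,5S)-1-[(2,4-dimethoxyphenyl)methyl]-2,5-dimethylthiolan-1-ium tetrafluoroborate (1.3 equiv)
Product: 17 hexamethyl ether (2S,3S)-2-(2,4-dimethoxyphenyl)-3-(3,5-dimethoxyphenyl)-4-methoxy-6-[(E)-2-(4-methoxyphenyl)ethenyl]-2,3-dihydro-1-benzofuran, via ortho-quinone methide 14 (not isolated), via sulfonium benzylide 15 (not isolated), via phenoxide sulfonium betaine 16 (not isolated)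
Conditions: Cs2CO3 (3 equiv), CH2Cl2/MeCN, −20 → 0 °C
Reagents that add atoms: none
Why: Cs2CO3 deprotonates the phenol of 7, which expels sulfinate (E1cB) to give quinone methide 14, and deprotonates 13 at the benzylic carbon to give ylide 15; conjugate addition of the ylide carbon to the exocyclic carbon of 14 forms C2–C3 and rearomatises ring A to betaine 16. The phenoxide of 16 then closes the dihydrofuran ring by 5-exo-tet SN2 displacement of the thiolane at C2 (O1–C2), releasing sulfide 11 for recovery. The closest known reaction types are the formal [4+1] annulation of ortho-quinone methides released from 2-(sulfonylmethyl)phenols with sulfonium ylides to trans-2,3-dihydrobenzofurans, and benzylide transfer from 2,5-dimethylthiolanium salts to aldehydes, which serves as the model for the facial bias. C2 is controlled by the sulfide: in the ylide conformer with the aryl group syn to the sulfur lone pair, the face next to the ring methyl cis to the ylide carbon is blocked, C3 bonds to the open face, and inversion in the closure should then give 2S. C3 is set relative to C2 in the addition step through the approach that keeps the two aryl groups apart, and because the closure is stereospecific this betaine should give the trans (2S,3S) product. The step needs attack at the exocyclic carbon only and addition faster than ylide decay or O-benzylation of the phenoxide; the first is secured because only that addition restores the aromaticity of ring A (the electron-rich stilbene is no acceptor), the second because the resorcinol-type oxygenation of ring A makes sulfinate loss easy and reversible, so the quinone methide is supplied steadily at low concentration.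

Step 9
Reactants: 17 (2S,3S)-2-(2,4-dimethoxyphenyl)-3-(3,5-dimethoxyphenyl)-4-methoxy-6-[(E)-2-(4-methoxyphenyl)ethenyl]-2,3-dihydro-1-benzofuran
Product: 18 4-[(2S,3S)-3-(3,5-dihydroxyphenyl)-4-hydroxy-6-[(E)-2-(4-hydroxyphenyl)ethenyl]-2,3-dihydro-1-benzofuran-2-yl]benzene-1,3-diol (target)
Conditions: BBr3 (1 M in CH2Cl2, 15 equiv), CH2Cl2, −78 → 0 °C; then ice/MeOH
Reagents that add atoms: none
Why: Lewis acid ether cleavage, in which BBr3 complexes each methoxy oxygen and bromide removes the methyl group by SN2, so that the intended pathway breaks no bond at C2 or C3 and the cold quench should spare the stilbene.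

**Compound list**

1 | 4-bromo-2,6-dimethoxybenzaldehyde | COc1cc(Br)cc(OC)c1C=O | starting material
2 | 4-methoxystyrene | COc1ccc(C=C)cc1 | starting material
3 | 2,6-dimethoxy-4-[(E)-2-(4-methoxyphenyl)ethenyl]benzaldehyde | COc1ccc(/C=C/c2cc(OC)c(C=O)c(OC)c2)cc1 | intermediate
4 | 2-hydroxy-6-methoxy-4-[(E)-2-(4-methoxyphenyl)ethenyl]benzaldehyde | COc1ccc(/C=C/c2cc(O)c(C=O)c(OC)c2)cc1 | intermediate
5 | 3,5-dimethoxyphenylmagnesium bromide | COc1cc(OC)cc([Mg]Br)c1 | starting material
6 | 2-[(3,5-dimethoxyphenyl)(hydroxy)methyl]-3-methoxy-5-[(E)-2-(4-methoxyphenyl)ethenyl]phenol, racemic | COc1ccc(/C=C/c2cc(O)c(C(O)c3cc(OC)cc(OC)c3)c(OC)c2)cc1 | intermediate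
7 | 2-[(3,5-dimethoxyphenyl)(4-methylbenzenesulfonyl)methyl]-3-methoxy-5-[(E)-2-(4-methoxyphenyl)ethenyl]phenol, racemic | COc1ccc(/C=C/c2cc(O)c(C(c3cc(OC)cc(OC)c3)S(=O)(=O)c3ccc(C)cc3)c(OC)c2)cc1 | intermediate
8 | (2R,5R)-hexane-2,5-diol | C[C@@H](O)CC[C@@H](C)O | starting material
9 | (2R,5R)-hexane-2,5-diyl dimethanesulfonate | C[C@@H](OS(C)(=O)=O)CC[C@@H](C)OS(C)(=O)=O | intermediate
10 | sodium (2S,5R)-5-(methanesulfonyloxy)hexane-2-thiolate (monothiolate) | C[C@H]([S-])CC[C@@H](C)OS(C)(=O)=O.[Na+] | intermediate
11 | (2S,5S)-2,5-dimethylthiolane | C[C@H]1CC[C@H](C)S1 | intermediate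
12 | 2,4-dimethoxybenzyl alcohol | COc1ccc(CO)c(OC)c1 | starting material
13 | (2S,5S)-1-[(2,4-dimethoxyphenyl)methyl]-2,5-dimethylthiolan-1-ium tetrafluoroborate | C[C@H]1CC[C@H](C)[S+]1Cc1ccc(OC)cc1OC.F[B-](F)(F)F | intermediate
14 | 6-[(3,5-dimethoxyphenyl)methylidene]-5-methoxy-3-[(E)-2-(4-methoxyphenyl)ethenyl]cyclohexa-2,4-dien-1-one (ortho-quinone methide, exocyclic geometry not fixed) | COc1ccc(/C=C/C2=CC(=O)C(=Cc3cc(OC)cc(OC)c3)C(OC)=C2)cc1 | intermediate
15 | (2S,5S)-2,5-dimethylthiolan-1-ium-1-yl (2,4-dimethoxyphenyl)methanide (sulfonium benzylide) | C[C@H]1CC[C@H](C)[S+]1[CH-]c1ccc(OC)cc1OC | intermediate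
16 | 2-[(1S,2R)-2-(2,4-dimethoxyphenyl)-1-(3,5-dimethoxyphenyl)-2-[(2S,5S)-2,5-dimethylthiolan-1-ium-1-yl]ethyl]-3-methoxy-5-[(E)-2-(4-methoxyphenyl)ethenyl]phenolate (betaine) | C[C@H]1CC[C@H](C)[S+]1[C@@H](c1ccc(OC)cc1OC)[C@@H](c1cc(OC)cc(OC)c1)c1c([O-])cc(/C=C/c2ccc(OC)cc2)cc1OC | intermediate
17 | (2S,3S)-2-(2,4-dimethoxyphenyl)-3-(3,5-dimethoxyphenyl)-4-methoxy-6-[(E)-2-(4-methoxyphenyl)ethenyl]-2,3-dihydro-1-benzofuran | COc1ccc(/C=C/c2cc(OC)c3c(c2)O[C@H](c2ccc(OC)cc2OC)[C@H]3c2cc(OC)cc(OC)c2)cc1 | intermediate
18 | 4-[(2S,3S)-3-(3,5-dihydroxyphenyl)-4-hydroxy-6-[(E)-2-(4-hydroxyphenyl)ethenyl]-2,3-dihydro-1-benzofuran-2-yl]benzene-1,3-diol | Oc1ccc(/C=C/c2cc(O)c3c(c2)O[C@H](c2ccc(O)cc2O)[C@H]3c2cc(O)cc(O)c2)cc1 | target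

**Step count**

Total steps: 9.
Longest linear sequence: 6 steps (1 → 3 → 4 → 6 → 7 → 17 → 18); the sulfonium branch (8 → 9 → 11 → 13) joins at step 8.

**Steps most likely to fail**

1. Step 8. Several processes can erode the outcome:
   - The ortho-methoxy group of the benzylide may populate the second ylide conformer and so lower the facial discrimination at C2.
   - Syn approach to the quinone methide would give the cis isomer.
   - The ylide may be lost by β-elimination (ring opening) of the thiolanium unit, or the salt may O-benzylate the phenoxide of 7 before sulfinate is expelled.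

   Fallback: it sets out from sulfone 7 and alcohol 12 and comes back at 17. Alcohol 12, tetrahydrothiophene and HBF4·OEt2 (CH2Cl2, 0 °C) should give the unhindered achiral salt 1-[(2,4-dimethoxyphenyl)methyl]thiolan-1-ium tetrafluoroborate F1. F1 and 7 with Cs2CO3 in CH2Cl2 at room temperature should give the trans-dihydrobenzofuran as the racemate, that is 17 together with the (2R,3R)-enantiomer of 17 F2. Preparative chromatography on a polysaccharide-carbamate chiral stationary phase then separates 17 from F2, and the absolute configuration is assigned after step 9 by chiroptical comparison with the natural product.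

2. Step 9. BBr3 may ionise the O1–C2 bond, a benzylic ether flanked by an ortho,para-dioxygenated aryl group. This would lead to ring opening, epimerisation at C2 or Friedel–Crafts oligomerisation, and HBr formed on quenching may add to the stilbene.

   Fallback: it sets out from 17 and ends at 18. Nucleophilic demethylation with sodium ethanethiolate (NaSEt, large excess) in DMF at 130–150 °C under argon, followed by cold dilute HCl, removes the methyl groups by SN2 attack of thiolate under basic, cation-free conditions. No new compound is isolated on the way (F0).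

3. Step 7. The 2,4-dimethoxybenzyl cation may alkylate another electron-rich ring (Friedel–Crafts oligomerisation) faster than the hindered secondary-alkyl sulfide captures it, and the water formed may reverse the salt.

   Fallback: it sets out from 12 and comes back at 13. SOCl2 in Et2O at 0 °C should convert 12 into 2,4-dimethoxybenzyl chloride F3, which is used at once. F3, sulfide 11 and AgBF4 in CH2Cl2 at −20 °C should give 13 by halide abstraction and S-alkylation without any Brønsted acid; AgCl is filtered off.

**Further compounds**

F1 | step 8 | 1-[(2,4-dimethoxyphenyl)methyl]thiolan-1-ium tetrafluoroborate | COc1ccc(C[S+]2CCCC2)c(OC)c1.F[B-](F)(F)F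
F2 | step 8 | (2R,3R)-2-(2,4-dimethoxyphenyl)-3-(3,5-dimethoxyphenyl)-4-methoxy-6-[(E)-2-(4-methoxyphenyl)ethenyl]-2,3-dihydro-1-benzofuran, the (2R,3R)-enantiomer of 17 | COc1ccc(/C=C/c2cc(OC)c3c(c2)O[C@@H](c2ccc(OC)cc2OC)[C@@H]3c2cc(OC)cc(OC)c2)cc1
F0 | step 9 | none | none
F3 | step 7 | 2,4-dimethoxybenzyl chloride | COc1ccc(CCl)c(OC)c1
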